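**Assumption (one line):** carbons carry iridal numbers (C1 = CHO, C3 = CH2O‑decanoyl, C6–C11 = cyclohexane, C26 = CH3 on C10, C27 = carbinol carbon of the spiro ring, C28 = CH2OAc); the chiral acid in step 6 is taken as the enantiomer that delivers the drawn configuration.

## Retrosynthetic overview

1. Spiro‑cyclopentane, formed last: C27–C14 by intramolecular carbonyl‑ene (Prins‑type) closure of the C11‑formyl seco‑ring‑A cyclohexane 26 onto the 14,15‑olefin, as presumed for 11‑formyl iridals. Transfer of H‑16 gives C14, C27 and the 15,17,19‑triene in the same step.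
2. Cyclohexane, formed first: C6–C11 (the ring‑B bond of the oxidosqualene‑type cyclization) by enantioselective cation–olefin cyclization of a C6 allyl cation onto the 10,11‑enol of β‑keto thioester 12. C11 is then quaternized with iodide 22 and C10 methylated.
3. Cation precursor 12: the tetrasubstituted C2=C7 olefin comes from anti‑carbomagnesiation of alkynol 9 and trapping with aldehyde 5; 9 comes from an acetothioacetate dianion and 4‑chlorobut‑2‑yn‑1‑ol.
4. Side chain 22: Wittig reaction on 1,3‑diacetoxyacetone, then Pd allyl–alkenyl coupling with a dienylboronate made from (E)‑β‑ocimene.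

## Route

Step 1
Reactants: 1 pent‑4‑en‑1‑ol; 2 decanoyl chloride
Product: 3 pent‑4‑en‑1‑yl decanoate
Conditions: Et3N, DMAP (cat.), CH2Cl2, 0 °C → rt
Reagents that add atoms: none
Why: DMAP‑catalysed acylation of a primary alcohol by an acid chloride installs the C3 decanoate at the start, and every later step is chosen to leave primary esters untouched.

Step 2
Reactants: 3 pent‑4‑en‑1‑yl decanoate
Product: 5 4‑oxobutyl decanoate, via ozonide 4 (not isolated)
Conditions: O3, CH2Cl2, −78 °C; then PPh3, −78 °C → rt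
Reagents that add atoms: ozone, O=[O+][O-]
Why: Ozonolysis with reductive work‑up cleaves the terminal olefin to the aldehyde that supplies C3–C6.

Step 3
Reactants: 6 S‑tert‑butyl 3‑oxobutanethioate; 7 4‑chlorobut‑2‑yn‑1‑ol
Product: 9 S‑tert‑butyl 8‑hydroxy‑3‑oxooct‑6‑ynethioate, via dianion 8 (not isolated)
Conditions: LiN(i‑Pr)2 (3.1 equiv), THF, −78 → 0 °C; then 7, −78 → 0 °C; aq NH4Cl
Reagents that add atoms: none
Why: Huckin–Weiler γ‑alkylation of the acetothioacetate dianion by the propargylic chloride (the third equivalent of base covers the hydroxyl) joins C8–C9 and gives C1–C2≡C7–C8–C9–C10–C11–C27 in one step.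

Step 4
Reactants: 9 S‑tert‑butyl 8‑hydroxy‑3‑oxooct‑6‑ynethioate; 5 4‑oxobutyl decanoate
Product: 11 S‑tert‑butyl (6Z)‑6‑[4‑(decanoyloxy)‑1‑hydroxybutyl]‑8‑hydroxy‑7‑methyl‑3‑oxooct‑6‑enethioate, via alkenylmagnesium chelate 10 (not isolated)
Conditions: MeMgBr (4 equiv), CuI (10 mol %), THF, 0 °C → rt; then 5 (2.5 equiv), −78 → 0 °C; aq NH4Cl
Reagents that add atoms: methylmagnesium bromide, C[Mg]Br
Why: Hydroxyl‑directed anti‑carbomagnesiation of the propargylic alkoxide (Duboudin/Fallis type, the β‑keto thioester being masked as its magnesium enolate) puts CH3 on C2 and magnesium on C7 cis to C1, and the chelated alkenyl Grignard then adds to the aldehyde far faster than to the ester, so C2=C7 is formed with C1 cis to C6 as in the target; the carbinol centre is racemic and is erased in step 6.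

Step 5
Reactants: 11 the diol from step 4
Product: 12 S‑tert‑butyl (6Z)‑6‑[4‑(decanoyloxy)‑1‑hydroxybutyl]‑7‑methyl‑3‑oxo‑8‑[(triethylsilyl)oxy]oct‑6‑enethioate
Conditions: Et3SiCl, imidazole, CH2Cl2, −40 °C
Reagents that add atoms: chlorotriethylsilane, CC[Si](Cl)(CC)CC
Why: Selective silylation of the primary allylic hydroxyl over the secondary one leaves only the C6 hydroxyl to ionise and masks C1 in a form that step 14 oxidises directly.

Step 6
Reactants: 12 the mono‑silyl ether from step 5
Product: 13 S‑tert‑butyl (2S,3Z)‑2‑[3‑(decanoyloxy)propyl]‑6‑oxo‑3‑{1‑[(triethylsilyl)oxy]propan‑2‑ylidene}cyclohexane‑1‑carbothioate (C11 epimers and enol; C6 as in the target)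
Conditions: 3,3'‑bis(2,4,6‑triisopropylphenyl)‑1,1'‑binaphthyl‑2,2'‑diyl N‑triflylphosphoramide (10 mol %, used as whichever enantiomer delivers (2S)‑13), 5 Å molecular sieves, toluene, −40 °C
Reagents that add atoms: none
Why: Proposed new method: the strong chiral Brønsted acid ionises the secondary allylic alcohol to a C6–C7–C2 allyl cation held as a contact ion pair by the phosphoramide anion, which also hydrogen‑bonds the enol of the β‑keto thioester, so the 10,11‑enol double bond captures C6 on one face (six‑membered ring; attack at C2 would need an eight‑membered ring) and sets C6 while the C2=C7 geometry is kept at low temperature; the closest known reactions are β‑keto‑ester‑terminated cation–olefin cyclizations and chiral‑phosphoric‑acid‑catalysed intramolecular substitutions of allylic alcohols.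

Step 7
Reactants: 14 (E)‑β‑ocimene; 15 4,4,5,5‑tetramethyl‑2‑vinyl‑1,3,2‑dioxaborolane
Product: 16 2‑[(1E,3E)‑3,7‑dimethylocta‑1,3,6‑trien‑1‑yl]‑4,4,5,5‑tetramethyl‑1,3,2‑dioxaborolane
Conditions: second‑generation Grubbs catalyst RuCl2(=CHPh)(H2IMes)(PCy3) (5 mol %), CH2Cl2, 40 °C
Reagents that add atoms: none
Why: Olefin cross‑metathesis takes place at the monosubstituted terminus of the diene (the trisubstituted olefins are much slower) and gives the E‑alkenylboronate with loss of ethene.

Step 8
Reactants: 17 (3‑hydroxypropyl)triphenylphosphonium bromide; 18 2‑oxopropane‑1,3‑diyl diacetate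
Product: 20 2‑[(acetyloxy)methyl]‑5‑hydroxypent‑2‑en‑1‑yl acetate, via oxido ylide 19 (not isolated)
Conditions: NaN(SiMe3)2 (2.05 equiv), THF, −78 → 0 °C; then 18, −78 °C → rt
Reagents that add atoms: none
Why: Wittig olefination of the symmetrical, activated ketone by the γ‑oxido ylide gives the trisubstituted olefin with no geometry to control at this stage.

Step 9
Reactants: 20 the diacetate from step 8; 16 the dienylboronate from step 7
Product: 21 (2Z,4E,6E)‑2‑(3‑hydroxypropylidene)‑6,10‑dimethylundeca‑4,6,9‑trien‑1‑yl acetate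
Conditions: Pd(PPh3)4 (5 mol %), KF, THF–H2O, 50 °C; 20 in twofold excess
Reagents that add atoms: none
Why: Allyl–alkenyl Suzuki–Miyaura coupling through a π‑allylpalladium intermediate: the less hindered acetate (trans to the chain) ionises to the syn π‑allyl, and the dienyl group is delivered to the CH2 terminus, so C13 stays cis to the remaining CH2OAc and the skipped 14,17,19‑triene is formed.

Step 10
Reactants: 21 the alcohol from step 9
Product: 22 (2Z,4E,6E)‑2‑(3‑iodopropylidene)‑6,10‑dimethylundeca‑4,6,9‑trien‑1‑yl acetate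
Conditions: I2, PPh3, imidazole, CH2Cl2, 0 °C
Reagents that add atoms: iodine, II
Why: Appel iodination converts the primary alcohol into the alkylating agent under neutral conditions that spare the acetate and the skipped triene.

Step 11
Reactants: 13 the cyclic β‑keto thioester from step 6; 22 the iodide from step 10
Product: 23 S‑tert‑butyl (1R,2R,3Z)‑1‑{(3Z,6E,8E)‑4‑[(acetyloxy)methyl]‑8,12‑dimethyltrideca‑3,6,8,11‑tetraen‑1‑yl}‑2‑[3‑(decanoyloxy)propyl]‑6‑oxo‑3‑{1‑[(triethylsilyl)oxy]propan‑2‑ylidene}cyclohexane‑1‑carbothioate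
Conditions: Cs2CO3, DMF, 0 °C → rt
Reagents that add atoms: none
Why: C‑alkylation of the soft β‑keto thioester enolate by the primary iodide creates quaternary C11; allylic strain on both sides holds the C6 chain pseudo‑axial, so the electrophile enters anti to it and C12 ends trans to C5 as in the target.

Step 12
Reactants: 23 the quaternary β‑keto thioester from step 11
Product: 24 the (6R,10S,11R) tertiary alcohol, that is 23 with C10 converted into C(CH3)OH
Conditions: MeLi, CeCl3, THF, −78 °C
Reagents that add atoms: methyllithium, [Li]C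
Why: Imamoto organocerium 1,2‑addition is selective for the ketone over the esters and the hindered thioester, and methyl enters equatorially because the axial trajectory is blocked by the syn‑axial C6 chain, giving C10 with OH cis to C5 and C27.

Step 13
Reactants: 24 the tertiary alcohol from step 12
Product: 25 the (6R,10S,11S) 1,3‑diol, that is 24 with the thioester reduced to CH2OH
Conditions: LiBH4 (1.5 equiv), THF, 0 °C
Reagents that add atoms: none
Why: Borohydride reduction of a thioester, assisted by the neighbouring C10 alkoxyborohydride, is much faster than reduction of the acetate and decanoate and gives the C27 primary alcohol.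

Step 14
Reactants: 25 the diol from step 13
Product: 26 the (6R,10S,11R) dialdehyde with C1 enal, C27 aldehyde and free C10 hydroxyl
Conditions: (COCl)2, DMSO, CH2Cl2, −78 °C; Et3N, −78 → −20 °C; used at once
Reagents that add atoms: none
Why: Swern oxidation converts the C27 primary alcohol into the aldehyde and the primary allylic triethylsilyl ether at C1 directly into the enal (a known behaviour of primary triethylsilyl ethers), while the tertiary alcohol cannot be oxidised.

Step 15
Reactants: 26 the dialdehyde from step 14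
Product: 27 the target (6R,10S,11S,14R,27R; 2(7)Z,15E,17E,19E)
Conditions: MeAl(OAr)2 (3 equiv; Ar = 4‑bromo‑2,6‑di‑tert‑butylphenyl; made from Me3Al and ArOH, 2 equiv), CH2Cl2, −78 → −40 °C; aq Rochelle salt
Reagents that add atoms: none
Why: Type‑1 intramolecular carbonyl‑ene (Prins‑type) reaction: the bulky monodentate aluminium Lewis acid sits on the aldehyde oxygen turned away from the C10 methyl and aluminoxy groups (OH ends syn to C6), the 14,15‑olefin adds through a trans‑fused chair‑like transition state that sets C14 and C27 trans, and the doubly allylic H‑16 (cis to H‑14, with C17 held in the olefin plane away from CH2OAc) is the hydrogen passed to oxygen, which gives the conjugated 15E,17E,19E‑triene directly.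

## Compound list

1 | pent‑4‑en‑1‑ol | C=CCCCO | starting material
2 | decanoyl chloride | CCCCCCCCCC(=O)Cl | starting material
3 | pent‑4‑en‑1‑yl decanoate | CCCCCCCCCC(=O)OCCCC=C | intermediate
4 | 3‑(1,2,4‑trioxolan‑3‑yl)propyl decanoate (ozonide) | CCCCCCCCCC(=O)OCCCC1OCOO1 | intermediate
5 | 4‑oxobutyl decanoate | CCCCCCCCCC(=O)OCCCC=O | intermediate
6 | S‑tert‑butyl 3‑oxobutanethioate | CC(=O)CC(=O)SC(C)(C)C | starting material
7 | 4‑chlorobut‑2‑yn‑1‑ol | OCC#CCCl | starting material
8 | dilithium dianion of 6 | [Li+].[Li+].[CH2-]C(=O)[CH-]C(=O)SC(C)(C)C | intermediate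
9 | S‑tert‑butyl 8‑hydroxy‑3‑oxooct‑6‑ynethioate | OCC#CCCC(=O)CC(=O)SC(C)(C)C | intermediate
10 | alkenylmagnesium chelate (C7–MgBr cis to C1–OMgBr, magnesium enolate) | Br[Mg]OC/C(C)=C(\[Mg]Br)CCC(O[Mg]Br)=CC(=O)SC(C)(C)C | intermediate
11 | S‑tert‑butyl (6Z)‑6‑[4‑(decanoyloxy)‑1‑hydroxybutyl]‑8‑hydroxy‑7‑methyl‑3‑oxooct‑6‑enethioate (racemic carbinol) | OC/C(C)=C(/CCC(=O)CC(=O)SC(C)(C)C)C(O)CCCOC(=O)CCCCCCCCC | intermediate
12 | S‑tert‑butyl (6Z)‑6‑[4‑(decanoyloxy)‑1‑hydroxybutyl]‑7‑methyl‑3‑oxo‑8‑[(triethylsilyl)oxy]oct‑6‑enethioate | CC[Si](CC)(CC)OC/C(C)=C(/CCC(=O)CC(=O)SC(C)(C)C)C(O)CCCOC(=O)CCCCCCCCC | intermediate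
13 | S‑tert‑butyl (2S,3Z)‑2‑[3‑(decanoyloxy)propyl]‑6‑oxo‑3‑{1‑[(triethylsilyl)oxy]propan‑2‑ylidene}cyclohexane‑1‑carbothioate | O=C1CC\C(=C(/C)CO[Si](CC)(CC)CC)[C@@H](CCCOC(=O)CCCCCCCCC)C1C(=O)SC(C)(C)C | intermediate
14 | (E)‑β‑ocimene, (3E)‑3,7‑dimethylocta‑1,3,6‑triene | C=C/C(C)=C/CC=C(C)C | starting material
15 | 4,4,5,5‑tetramethyl‑2‑vinyl‑1,3,2‑dioxaborolane | C=CB1OC(C)(C)C(C)(C)O1 | starting material
16 | 2‑[(1E,3E)‑3,7‑dimethylocta‑1,3,6‑trien‑1‑yl]‑4,4,5,5‑tetramethyl‑1,3,2‑dioxaborolane | CC1(C)OB(/C=C/C(C)=C/CC=C(C)C)OC1(C)C | intermediate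
17 | (3‑hydroxypropyl)triphenylphosphonium bromide | OCCC[P+](c1ccccc1)(c1ccccc1)c1ccccc1.[Br-] | starting material
18 | 2‑oxopropane‑1,3‑diyl diacetate (1,3‑diacetoxyacetone) | CC(=O)OCC(=O)COC(C)=O | starting material
19 | sodium 3‑(triphenylphosphoranylidene)propan‑1‑olate (oxido ylide) | [Na+].[O-]CCC=P(c1ccccc1)(c1ccccc1)c1ccccc1 | intermediate
20 | 2‑[(acetyloxy)methyl]‑5‑hydroxypent‑2‑en‑1‑yl acetate | OCCC=C(COC(C)=O)COC(C)=O | intermediate
21 | (2Z,4E,6E)‑2‑(3‑hydroxypropylidene)‑6,10‑dimethylundeca‑4,6,9‑trien‑1‑yl acetate | OCC/C=C(\COC(C)=O)C/C=C/C(C)=C/CC=C(C)C | intermediate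
22 | (2Z,4E,6E)‑2‑(3‑iodopropylidene)‑6,10‑dimethylundeca‑4,6,9‑trien‑1‑yl acetate | ICC/C=C(\COC(C)=O)C/C=C/C(C)=C/CC=C(C)C | intermediate
23 | S‑tert‑butyl (1R,2R,3Z)‑1‑{(3Z,6E,8E)‑4‑[(acetyloxy)methyl]‑8,12‑dimethyltrideca‑3,6,8,11‑tetraen‑1‑yl}‑2‑[3‑(decanoyloxy)propyl]‑6‑oxo‑3‑{1‑[(triethylsilyl)oxy]propan‑2‑ylidene}cyclohexane‑1‑carbothioate | O=C1CC\C(=C(/C)CO[Si](CC)(CC)CC)[C@@H](CCCOC(=O)CCCCCCCCC)[C@]1(C(=O)SC(C)(C)C)CC/C=C(\COC(C)=O)C/C=C/C(C)=C/CC=C(C)C | intermediate
24 | (6R,10S,11R) tertiary alcohol: 23 with C10 as C(CH3)OH | C[C@]1(O)CC\C(=C(/C)CO[Si](CC)(CC)CC)[C@@H](CCCOC(=O)CCCCCCCCC)[C@]1(C(=O)SC(C)(C)C)CC/C=C(\COC(C)=O)C/C=C/C(C)=C/CC=C(C)C | intermediate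
25 | (6R,10S,11S) diol: 24 with C27 as CH2OH | C[C@]1(O)CC\C(=C(/C)CO[Si](CC)(CC)CC)[C@@H](CCCOC(=O)CCCCCCCCC)[C@]1(CO)CC/C=C(\COC(C)=O)C/C=C/C(C)=C/CC=C(C)C | intermediate
26 | (6R,10S,11R) dialdehyde: C1 enal (2(7)Z), C27 aldehyde, free C10–OH, 14Z,17E,19E side chain | C[C@]1(O)CC\C(=C(/C)C=O)[C@@H](CCCOC(=O)CCCCCCCCC)[C@]1(C=O)CC/C=C(\COC(C)=O)C/C=C/C(C)=C/CC=C(C)C | intermediate
27 | CNP0271899.1, the 3‑O‑decanoyl 28‑O‑acetyl spiroiridal (6R,10S,11S,14R,27R; 2(7)Z,15E,17E,19E) | CCCCCCCCCC(=O)OCCC[C@@H]1/C(=C(/C)C=O)CC[C@](C)(O)[C@@]12CC[C@H](\C(=C/C=C/C(C)=C/CC=C(C)C)COC(C)=O)[C@H]2O | target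

## Step count

Total: 15 steps. Longest linear sequence: 10 steps (steps 1, 2, 4, 5, 6, 11, 12, 13, 14, 15).

## The three steps most likely to fail

**Step 6** (enantioselective cation–olefin cyclization; it can fail in ee, by loss of the silyl ether, or by scrambling of the C2=C7 geometry). The fallback sets out from 12. Its C6 hydroxyl is acylated with methyl chloroformate and pyridine to give the allylic methyl carbonate of 12, F2. F2 is then cyclized with zerovalent palladium, Pd2(dba)3 with the (R,R)‑DACH‑phenyl Trost ligand in CH2Cl2, so that a ligand‑controlled π‑allylpalladium alkylation of the β‑keto thioester replaces the Brønsted‑acid ion pair. The fallback comes back to the route at 13.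

**Step 15** (carbonyl‑ene closure; it can give the cis alcohol, the wrong C27 face, or suffer retro‑aldol cleavage of the free β‑hydroxy aldehyde). The fallback sets out from 26. The ring is closed with Me2AlCl in CH2Cl2 at −78 °C, a concerted cis‑selective ene reaction, accepting the C27 epimer of the target, F3. F3 is oxidised with Dess–Martin periodinane to the spiro‑cyclopentanone F4. F4 is reduced with Me4NBH(OAc)3 in MeCN–AcOH at −40 °C, where the C10 hydroxyl delivers hydride intramolecularly (1,3‑anti) and the enal, which has no directing hydroxyl, is left alone. C27 is thus set by directed reduction and not by the ene transition state, and the fallback comes back at 27.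

**Step 4** (carbomagnesiation with the less reactive methyl Grignard next to a thioester enolate, and direct trapping by the aldehyde). The fallback sets out from 9. The alkenylmagnesium chelate is quenched with I2 to give the vinyl iodide S‑tert‑butyl (6Z)‑8‑hydroxy‑6‑iodo‑7‑methyl‑3‑oxooct‑6‑enethioate, F1. F1 and aldehyde 5 are then joined by a Nozaki–Hiyama–Kishi coupling (CrCl2, NiCl2 cat., DMF), which tolerates the ester, the thioester and the free hydroxyl. The fallback comes back at 11.

## Further compounds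

F1 | step 4 | S‑tert‑butyl (6Z)‑8‑hydroxy‑6‑iodo‑7‑methyl‑3‑oxooct‑6‑enethioate | OC/C(C)=C(\I)CCC(=O)CC(=O)SC(C)(C)C
F2 | step 6 | allylic methyl carbonate of 12 (C6–OCO2CH3) | CC[Si](CC)(CC)OC/C(C)=C(/CCC(=O)CC(=O)SC(C)(C)C)C(OC(=O)OC)CCCOC(=O)CCCCCCCCC
F3 | step 15 | C27 epimer of 27 | CCCCCCCCCC(=O)OCCC[C@@H]1/C(=C(/C)C=O)CC[C@](C)(O)[C@@]12CC[C@H](\C(=C/C=C/C(C)=C/CC=C(C)C)COC(C)=O)[C@@H]2O
F4 | step 15 | spiro‑cyclopentanone (C27 ketone of 27) | CCCCCCCCCC(=O)OCCC[C@@H]1/C(=C(/C)C=O)CC[C@](C)(O)[C@@]12CC[C@H](\C(=C/C=C/C(C)=C/CC=C(C)C)COC(C)=O)C2=O
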